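**Plan**
- The retrosynthesis cuts the two depside C(=O)–O bonds (B–C first, then A–B), giving a ring A benzoic acid and two orsellinate esters. It then cuts the C1–CO2H bond of ring A back to an aryl triflate, that is, to a phenol oxygen on C1.
- Ring A, numbered from its ester-bearing carbon C1, has C2–OMe and C3–OMe beside C4–OH, with C5–H and C6–CH3. These are the two methoxy-bearing carbons and one carbonyl of dimethyl squarate plus an isopropenyl unit, so the ring is opened at C4–C5 to a 4-isopropenyl-4-silyloxycyclobutenone.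
- Forward, ring A is the only ring made: Grignard addition to the squarate, silylation, thermal ring expansion, then benzylation, desilylation, triflation and carbonylation put the carboxyl carbon on C1.
- The ring A acid is esterified with allyl orsellinate (ring B), the allyl ester is removed, the A–B acid is esterified with benzyl orsellinate (ring C), and hydrogenolysis frees the target.
- The target has no stereocentre; the one stereocentre of the route (the racemic carbinol carbon of the cyclobutenone) is erased in the ring opening.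

Key step: step 3

Remark: the two cyclobutenones are racemic and their SMILES show one enantiomer; nothing downstream depends on this centre.

**Step 1**
Reactants: 1 dimethyl squarate (3,4-dimethoxycyclobut-3-ene-1,2-dione); 2 isopropenylmagnesium bromide
Product: 3 rac-4-hydroxy-2,3-dimethoxy-4-(prop-1-en-2-yl)cyclobut-2-en-1-one
Conditions: 2 (1.05 equiv), THF, −78 °C; sat. aq. NH4Cl at −78 °C
Reagents that add atoms: none
Why: Grignard 1,2-addition to one of the two equivalent vinylogous-ester carbonyls of the squarate, where low temperature stops a second addition and the new carbinol centre forms as a racemate.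

**Step 2**
Reactants: 3 rac-4-hydroxy-2,3-dimethoxy-4-(prop-1-en-2-yl)cyclobut-2-en-1-one
Product: 4 rac-4-[(tert-butyldimethylsilyl)oxy]-2,3-dimethoxy-4-(prop-1-en-2-yl)cyclobut-2-en-1-one
Conditions: TBSOTf, 2,6-lutidine, CH2Cl2, −78 to 0 °C
Reagents that add atoms: tert-butyldimethylsilyl trifluoromethanesulfonate, CC(C)(C)[Si](C)(C)OS(=O)(=O)C(F)(F)F
Why: Silyl triflate with a hindered pyridine base is the standard O-silylation of tertiary alcohols, and the excess base and low temperature should keep the acid-sensitive hydroxycyclobutenone from ionising.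

**Step 3**
Reactants: 4 rac-4-[(tert-butyldimethylsilyl)oxy]-2,3-dimethoxy-4-(prop-1-en-2-yl)cyclobut-2-en-1-one
Product: 7 4-[(tert-butyldimethylsilyl)oxy]-2,3-dimethoxy-5-methylphenol, via dienylketene 5 (not isolated), via cyclohexa-2,4-dienone 6 (not isolated)
Conditions: degassed toluene, 110 °C, argon
Reagents that add atoms: none
Why: Heating should open the bond between the carbonyl carbon and the silyloxy carbon of the cyclobutenone in a conrotatory four-electron process in which the silyloxy donor rotates outward, so the isopropenyl group turns inward and lies cis to the ketene in 5. The ketene carbon and the terminal CH2 of the isopropenyl group then join in a thermal six-electron disrotatory electrocyclisation, which closes the six-membered ring A by forming its C4–C5 bond (ring A numbering), and dienone 6 enolises to the phenol 7. The closest known reaction type is the Moore rearrangement of 4-alkenyl-4-oxycyclobutenones derived from squarate esters. No stereocentre is created, and the racemic carbinol carbon of 4 becomes the sp2 carbon C1 of ring A. The step needs torquoselectivity in the ring opening, and the oxygen donor on the sp3 carbon secures it because its lone pairs favour outward rotation. The ketene oxygen emerges as the free C4–OH while the C1 oxygen stays silylated, so the two hydroquinone oxygens are differentiated and the methoxy groups sit on C2 and C3.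

**Step 4**
Reactants: 7 4-[(tert-butyldimethylsilyl)oxy]-2,3-dimethoxy-5-methylphenol
Product: 8 {[4-(benzyloxy)-2,3-dimethoxy-6-methylphenyl]oxy}(tert-butyl)dimethylsilane
Conditions: BnBr, K2CO3, dry acetone, 45 °C
Reagents that add atoms: benzyl bromide, BrCc1ccccc1
Why: Williamson O-benzylation of the only free phenol, with the aryl silyl ether shielded by its two ortho substituents (OMe and CH3) and unable to migrate to the para oxygen.

**Step 5**
Reactants: 8 {[4-(benzyloxy)-2,3-dimethoxy-6-methylphenyl]oxy}(tert-butyl)dimethylsilane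
Product: 9 4-(benzyloxy)-2,3-dimethoxy-6-methylphenol
Conditions: TBAF, AcOH, THF, 0 °C
Reagents that add atoms: none
Why: Fluoride cleavage of an aryl silyl ether, buffered with acetic acid so the electron-rich phenoxide is protonated at once and not left open to air oxidation.

**Step 6**
Reactants: 9 4-(benzyloxy)-2,3-dimethoxy-6-methylphenol
Product: 10 4-(benzyloxy)-2,3-dimethoxy-6-methylphenyl trifluoromethanesulfonate
Conditions: Tf2O, pyridine, CH2Cl2, 0 °C
Reagents that add atoms: trifluoromethanesulfonic anhydride, O=S(=O)(OS(=O)(=O)C(F)(F)F)C(F)(F)F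
Why: O-sulfonylation of a phenol with triflic anhydride and pyridine, which is reliable even for di-ortho-substituted phenols.

**Step 7**
Reactants: 10 4-(benzyloxy)-2,3-dimethoxy-6-methylphenyl trifluoromethanesulfonate
Product: 11 methyl 4-(benzyloxy)-2,3-dimethoxy-6-methylbenzoate
Conditions: Pd(OAc)2 (5 mol %), 1,3-bis(diphenylphosphino)propane, CO (1–3 atm), MeOH, Et3N, DMF, 75 °C
Reagents that add atoms: carbon monoxide, [C-]#[O+]; methanol, CO
Why: Palladium-catalysed alkoxycarbonylation of an aryl triflate, in which the triflate adds oxidatively to zerovalent palladium formed in situ, CO inserts and methanol cleaves the acylpalladium, with the chelating diphosphine being the usual ligand for this reaction of triflates.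

**Step 8**
Reactants: 11 methyl 4-(benzyloxy)-2,3-dimethoxy-6-methylbenzoate
Product: 12 4-(benzyloxy)-2,3-dimethoxy-6-methylbenzoic acid
Conditions: KOH, DMSO/H2O, 90 °C; then dilute HCl
Reagents that add atoms: potassium hydroxide, [K+].[OH-]
Why: Saponification with hydroxide in aqueous DMSO is the established way to hydrolyse di-ortho-substituted benzoates of the orsellinate type, and the benzyl and methyl ethers are inert to it.

**Step 9**
Reactants: 13 orsellinic acid (2,4-dihydroxy-6-methylbenzoic acid)
Product: 14 prop-2-en-1-yl 2,4-dihydroxy-6-methylbenzoate (allyl orsellinate)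
Conditions: allyl bromide (1.05 equiv), KHCO3, DMF, rt
Reagents that add atoms: allyl bromide, C=CCBr
Why: Carboxylate alkylation, in which hydrogencarbonate deprotonates only the carboxylic acid and leaves the phenols unalkylated, and room temperature avoids decarboxylation.

**Step 10**
Reactants: 12 4-(benzyloxy)-2,3-dimethoxy-6-methylbenzoic acid; 14 prop-2-en-1-yl 2,4-dihydroxy-6-methylbenzoate
Product: 16 prop-2-en-1-yl 4-{[4-(benzyloxy)-2,3-dimethoxy-6-methylbenzoyl]oxy}-2-hydroxy-6-methylbenzoate, via mixed trifluoroacetic anhydride 15 (not isolated)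
Conditions: TFAA, toluene, rt
Reagents that add atoms: none
Why: Depside esterification through the mixed trifluoroacetic anhydride, which activates even a di-ortho-substituted benzoic acid, and only the 4-OH of 14 reacts because the 2-OH is hydrogen-bonded to the ester carbonyl.

**Step 11**
Reactants: 16 prop-2-en-1-yl 4-{[4-(benzyloxy)-2,3-dimethoxy-6-methylbenzoyl]oxy}-2-hydroxy-6-methylbenzoate
Product: 17 4-{[4-(benzyloxy)-2,3-dimethoxy-6-methylbenzoyl]oxy}-2-hydroxy-6-methylbenzoic acid
Conditions: Pd(PPh3)4 (5 mol %), sodium 4-methylbenzenesulfinate (4-MeC6H4SO2Na), THF/MeOH, rt; then dilute HCl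
Reagents that add atoms: none
Why: Tsuji–Trost deallylation, in which a π-allylpalladium complex forms from the allyl ester and is captured by the non-basic sulfinate, so the aryl ester link and the benzyl ether are untouched.

**Step 12**
Reactants: 13 orsellinic acid (2,4-dihydroxy-6-methylbenzoic acid)
Product: 18 benzyl 2,4-dihydroxy-6-methylbenzoate (benzyl orsellinate)
Conditions: BnBr (1.05 equiv), KHCO3, DMF, rt
Reagents that add atoms: benzyl bromide, BrCc1ccccc1
Why: The same chemoselective carboxylate alkylation as in step 9, here with benzyl bromide.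

**Step 13**
Reactants: 17 4-{[4-(benzyloxy)-2,3-dimethoxy-6-methylbenzoyl]oxy}-2-hydroxy-6-methylbenzoic acid; 18 benzyl 2,4-dihydroxy-6-methylbenzoate
Product: 20 benzyl 4-[(4-{[4-(benzyloxy)-2,3-dimethoxy-6-methylbenzoyl]oxy}-2-hydroxy-6-methylbenzoyl)oxy]-2-hydroxy-6-methylbenzoate, via O-acylisourea 19 (not isolated)
Conditions: DCC, toluene/Et2O, rt
Reagents that add atoms: none
Why: Carbodiimide depside esterification, which tolerates a free ortho-hydroxy group on the acid because the two hydrogen-bonded 2-OH groups are poor nucleophiles and the 4-OH of 18 is the only phenol that attacks.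

**Step 14**
Reactants: 20 benzyl 4-[(4-{[4-(benzyloxy)-2,3-dimethoxy-6-methylbenzoyl]oxy}-2-hydroxy-6-methylbenzoyl)oxy]-2-hydroxy-6-methylbenzoate
Product: 21 4-[(4-{[4-hydroxy-2,3-dimethoxy-6-methylbenzoyl]oxy}-2-hydroxy-6-methylbenzoyl)oxy]-2-hydroxy-6-methylbenzoic acid (CNP0319613.0)
Conditions: H2 (1 atm), Pd on carbon (10% Pd), EtOAc, rt
Reagents that add atoms: none
Why: Catalytic hydrogenolysis removes the benzyl ether and the benzyl ester together while aryl esters and aryl methyl ethers are stable, and room temperature avoids decarboxylation of the salicylic-type acid.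

**Compound list**
1 | dimethyl squarate (3,4-dimethoxycyclobut-3-ene-1,2-dione) | COC1=C(OC)C(=O)C1=O | starting material
2 | isopropenylmagnesium bromide | CC(=C)[Mg]Br | starting material
3 | rac-4-hydroxy-2,3-dimethoxy-4-(prop-1-en-2-yl)cyclobut-2-en-1-one (one enantiomer drawn) | COC1=C(OC)[C@](O)(C(C)=C)C1=O | intermediate
4 | rac-4-[(tert-butyldimethylsilyl)oxy]-2,3-dimethoxy-4-(prop-1-en-2-yl)cyclobut-2-en-1-one (one enantiomer drawn) | COC1=C(OC)[C@](O[Si](C)(C)C(C)(C)C)(C(C)=C)C1=O | intermediate
5 | (3Z)-4-[(tert-butyldimethylsilyl)oxy]-2,3-dimethoxy-5-methylhexa-1,3,5-trien-1-one (dienylketene) | O=C=C(OC)/C(OC)=C(\C(C)=C)O[Si](C)(C)C(C)(C)C | intermediate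
6 | 4-[(tert-butyldimethylsilyl)oxy]-2,3-dimethoxy-5-methylcyclohexa-2,4-dien-1-one | O=C1CC(C)=C(O[Si](C)(C)C(C)(C)C)C(OC)=C1OC | intermediate
7 | 4-[(tert-butyldimethylsilyl)oxy]-2,3-dimethoxy-5-methylphenol | COc1c(O)cc(C)c(O[Si](C)(C)C(C)(C)C)c1OC | intermediate
8 | {[4-(benzyloxy)-2,3-dimethoxy-6-methylphenyl]oxy}(tert-butyl)dimethylsilane | COc1c(OCc2ccccc2)cc(C)c(O[Si](C)(C)C(C)(C)C)c1OC | intermediate
9 | 4-(benzyloxy)-2,3-dimethoxy-6-methylphenol | COc1c(OCc2ccccc2)cc(C)c(O)c1OC | intermediate
10 | 4-(benzyloxy)-2,3-dimethoxy-6-methylphenyl trifluoromethanesulfonate | COc1c(OCc2ccccc2)cc(C)c(OS(=O)(=O)C(F)(F)F)c1OC | intermediate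
11 | methyl 4-(benzyloxy)-2,3-dimethoxy-6-methylbenzoate | COC(=O)c1c(C)cc(OCc2ccccc2)c(OC)c1OC | intermediate
12 | 4-(benzyloxy)-2,3-dimethoxy-6-methylbenzoic acid | OC(=O)c1c(C)cc(OCc2ccccc2)c(OC)c1OC | intermediate
13 | orsellinic acid (2,4-dihydroxy-6-methylbenzoic acid) | Cc1cc(O)cc(O)c1C(=O)O | starting material
14 | prop-2-en-1-yl 2,4-dihydroxy-6-methylbenzoate (allyl orsellinate) | Cc1cc(O)cc(O)c1C(=O)OCC=C | intermediate
15 | 4-(benzyloxy)-2,3-dimethoxy-6-methylbenzoic trifluoroacetic anhydride | COc1c(OCc2ccccc2)cc(C)c(C(=O)OC(=O)C(F)(F)F)c1OC | intermediate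
16 | prop-2-en-1-yl 4-{[4-(benzyloxy)-2,3-dimethoxy-6-methylbenzoyl]oxy}-2-hydroxy-6-methylbenzoate | COc1c(OCc2ccccc2)cc(C)c(C(=O)Oc2cc(C)c(C(=O)OCC=C)c(O)c2)c1OC | intermediate
17 | 4-{[4-(benzyloxy)-2,3-dimethoxy-6-methylbenzoyl]oxy}-2-hydroxy-6-methylbenzoic acid | COc1c(OCc2ccccc2)cc(C)c(C(=O)Oc2cc(C)c(C(=O)O)c(O)c2)c1OC | intermediate
18 | benzyl 2,4-dihydroxy-6-methylbenzoate (benzyl orsellinate) | Cc1cc(O)cc(O)c1C(=O)OCc1ccccc1 | intermediate
19 | O-acylisourea of acid 17 with N,N'-dicyclohexylcarbodiimide | COc1c(OCc2ccccc2)cc(C)c(C(=O)Oc2cc(C)c(C(=O)OC(=NC3CCCCC3)NC3CCCCC3)c(O)c2)c1OC | intermediate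
20 | benzyl 4-[(4-{[4-(benzyloxy)-2,3-dimethoxy-6-methylbenzoyl]oxy}-2-hydroxy-6-methylbenzoyl)oxy]-2-hydroxy-6-methylbenzoate | COc1c(OCc2ccccc2)cc(C)c(C(=O)Oc2cc(C)c(C(=O)Oc3cc(C)c(C(=O)OCc4ccccc4)c(O)c3)c(O)c2)c1OC | intermediate
21 | 4-[(4-{[4-hydroxy-2,3-dimethoxy-6-methylbenzoyl]oxy}-2-hydroxy-6-methylbenzoyl)oxy]-2-hydroxy-6-methylbenzoic acid (CNP0319613.0) | COc1c(O)cc(C)c(C(=O)Oc2cc(C)c(C(=O)Oc3cc(C)c(C(=O)O)c(O)c3)c(O)c2)c1OC | target

**Step count**
Total: 14 steps. Longest linear sequence: 12 steps (steps 1–8, 10, 11, 13, 14, from dimethyl squarate).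

**Steps most likely to fail**

Step 7. The triflate sits between OMe and CH3 on an electron-rich ring, so oxidative addition and CO insertion may be slow. Sulfur–oxygen cleavage of the triflate by methanol and amine, or reduction to the arene, could then outrun ester formation. The fallback sets out from 10 and returns at 12. A Stille coupling with tributyl(vinyl)stannane (Pd(PPh3)4, LiCl, 1,4-dioxane, 100 °C) should give 1-(benzyloxy)-4-ethenyl-2,3-dimethoxy-5-methylbenzene F1. Lemieux–Johnson cleavage of the vinyl group (OsO4 cat., NaIO4, 2,6-lutidine, dioxane/H2O) should give 4-(benzyloxy)-2,3-dimethoxy-6-methylbenzaldehyde F2. Pinnick oxidation (NaClO2, NaH2PO4, 2-methylbut-2-ene, t-BuOH/H2O) then delivers acid 12, so that 11 and step 8 are bypassed.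

Step 13. The activated carboxyl of the free salicylic-type acid may rearrange to an unreactive N-acylurea, or be attacked by a phenol of a second acid molecule, before the weakly nucleophilic phenol 18 reacts. The fallback sets out from 16 and returns at 21. The ring B 2-OH is benzylated (BnBr, K2CO3, DMF, 50 °C) to prop-2-en-1-yl 2-(benzyloxy)-4-{[4-(benzyloxy)-2,3-dimethoxy-6-methylbenzoyl]oxy}-6-methylbenzoate F3. Deallylation as in step 11 gives 2-(benzyloxy)-4-{[4-(benzyloxy)-2,3-dimethoxy-6-methylbenzoyl]oxy}-6-methylbenzoic acid F4, which now carries no free phenol. With TFAA in toluene it forms the mixed trifluoroacetic anhydride of acid F4, F5, which acylates the 4-OH of 18 to benzyl 4-[(2-(benzyloxy)-4-{[4-(benzyloxy)-2,3-dimethoxy-6-methylbenzoyl]oxy}-6-methylbenzoyl)oxy]-2-hydroxy-6-methylbenzoate F6. Hydrogenolysis (H2, Pd on carbon, EtOAc) removes all three benzyl groups and gives 21.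

Step 2. The Lewis-acidic silyl triflate may ionise the tertiary carbinol, leading to loss of the hydroxyl and rearrangement to a cyclobutenedione, or silylation of the hindered alcohol may stall. The fallback sets out from 1 and returns at 4. The alcohol is never isolated: addition of 2 to 1 in THF at −78 °C gives bromomagnesium 2,3-dimethoxy-4-oxo-1-(prop-1-en-2-yl)cyclobut-2-en-1-olate F7. This alkoxide is silylated in the same flask with TBSOTf (−78 to 0 °C) before any aqueous contact, so that a more nucleophilic oxygen is silylated and no Brønsted acid is formed.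

**Further compounds**
F1 | step 7 | 1-(benzyloxy)-4-ethenyl-2,3-dimethoxy-5-methylbenzene | COc1c(OCc2ccccc2)cc(C)c(C=C)c1OC
F2 | step 7 | 4-(benzyloxy)-2,3-dimethoxy-6-methylbenzaldehyde | COc1c(OCc2ccccc2)cc(C)c(C=O)c1OC
F3 | step 13 | prop-2-en-1-yl 2-(benzyloxy)-4-{[4-(benzyloxy)-2,3-dimethoxy-6-methylbenzoyl]oxy}-6-methylbenzoate | COc1c(OCc2ccccc2)cc(C)c(C(=O)Oc2cc(C)c(C(=O)OCC=C)c(OCc3ccccc3)c2)c1OC
F4 | step 13 | 2-(benzyloxy)-4-{[4-(benzyloxy)-2,3-dimethoxy-6-methylbenzoyl]oxy}-6-methylbenzoic acid | COc1c(OCc2ccccc2)cc(C)c(C(=O)Oc2cc(C)c(C(=O)O)c(OCc3ccccc3)c2)c1OC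
F5 | step 13 | mixed trifluoroacetic anhydride of acid F4 | COc1c(OCc2ccccc2)cc(C)c(C(=O)Oc2cc(C)c(C(=O)OC(=O)C(F)(F)F)c(OCc3ccccc3)c2)c1OC
F6 | step 13 | benzyl 4-[(2-(benzyloxy)-4-{[4-(benzyloxy)-2,3-dimethoxy-6-methylbenzoyl]oxy}-6-methylbenzoyl)oxy]-2-hydroxy-6-methylbenzoate | COc1c(OCc2ccccc2)cc(C)c(C(=O)Oc2cc(C)c(C(=O)Oc3cc(C)c(C(=O)OCc4ccccc4)c(O)c3)c(OCc3ccccc3)c2)c1OC
F7 | step 2 | bromomagnesium 2,3-dimethoxy-4-oxo-1-(prop-1-en-2-yl)cyclobut-2-en-1-olate (racemic, one enantiomer drawn) | COC1=C(OC)[C@](O[Mg]Br)(C(C)=C)C1=O
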